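## Analysis of the target

Digriseophene A (16) is achiral and built from two identical benzophenone halves joined by one CH2 group, so the synthesis has regiochemistry to control but no stereocentre. In each half, ring A is an acylphloroglucinol: C1 carries the ketone, C2 and C6 carry OH, C3 the bridging CH2, C4 an OMe and C5 a hydrogen. Ring B is an orcinol-type ring: C1' is bonded to the ketone, C2' carries OMe, C4' OH and C6' a methyl group. Each ketone sits between four ortho substituents (O2, O6, O2', CH3 on C6'), which makes aryl–CO bond formation at that carbon by Friedel–Crafts chemistry unattractive. Ten aryl oxygens must end in two states: methyl ethers only at O4 and O2', free hydroxyls at O2, O6 and O4'. The sensitive parts are the electron-rich diarylmethane (prone to oxidation and to acid- or base-induced scission through quinone methides), the air-sensitive polyphenol in base, and the 2-hydroxy-2'-methoxybenzophenone motif, which can close to a xanthone in hot base. The strategy rests on ring B: oxygen at C2' and C4' and a methyl on C6' are the pattern of a folded chain ArC(=O)–CH2–CO–CH2–CO–CH2–CO–CH3. C1' is the CH2 next to the aryl ketone and C6' is the terminal methyl ketone carbon, so the C1'–C6' bond of both B rings can be made by aldol condensation.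

## Retrosynthetic reasoning

16 back to 15. The six free hydroxyls are masked as one kind of acid-labile acetal ether, so the last step cuts six O–CH2 bonds in a single operation and the free polyphenol never meets base or an oxidant.

15 back to 14 and 13. The O2'–CH3 bonds and the O4' acetals are removed in turn, leading to 13 with both ring B hydroxyls free. They differ there: O2'–H is hydrogen-bonded to the ketone, O4'–H is not. O4' is capped with the same acetal as the core rather than a silyl ether, because an aryl silyl ether is at risk under carbonate in a polar aprotic solvent and a freed O4' would be methylated irreversibly. The forward steps must cap O4' only, then methylate the chelated O2'.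

13 back to 11. This is the key disconnection: the C1'–C6' bond of both B rings is cut, together with the ring unsaturation formed by dehydration. Cutting here turns each aromatic ring B into an open 1-aryl-octane-1,3,5,7-tetraone arm. The tetra-ortho-substituted ketone then never has to be formed by joining two finished rings, because its carbon is already on ring A when ring B is folded. The forward reaction is a redox-neutral aldol condensation that must choose attack of the CH2 next to the aryl ketone on the terminal methyl ketone, on both arms.

11 back to 9 and 10. The bond between each ketone carbon and the neighbouring CH2 is cut, once in each half. The hindered carbonyl becomes the electrophile, as the bis(acyl imidazolide) 9 of diacid 5. The remaining seven carbons of each arm arrive in one piece as the terminal carbanion of triketone trianion 10, made from 8, so two molecules of 10 are joined to one molecule of 9. The forward reaction must C-acylate twice without proton-transfer losses.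

8 back to 6. The open triketone is the hydrolytic ring-opening product of the commercial pyranone 6, so no carbon–carbon bond is made for this fragment.

5 back to 4 and 3. The acid is the ester at the same oxidation level, and the four acetal ethers are removed to give tetraphenol 3. The acetals are chosen because they survive the strong bases of the acylation, the aqueous base of the folding and the methylation.

3 back to 2. The two C3–CH2 bonds are cut, giving two molecules of 2 and a one-carbon electrophile at the aldehyde oxidation level. C3 and C5 of 2 are equivalent, so the symmetric bridge has no regiochemical issue.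

2 back to 1. The O4–CH3 bond is cut. In 1 only O4–H is not hydrogen-bonded to the ester, which allows selective methylation.

## Alternatives that were turned down

Alternative 1: Both A rings are disconnected into a four-carbon and a two-carbon piece. Forward, two molecules of cyclobutenone A1 are heated with the skipped bis(ynol ether) A2. Each A1 opens to a vinylketene, adds to one alkyne unit by [2+2] cycloaddition, and the new cyclobutenone opens and closes by 6π electrocyclisation to a phenol (Danheiser benzannulation, twice), giving diarylmethane A3.
- For it: the OH, OMe and protected oxygen of ring A are set by the reaction, the bridge is built in, and no oligomers can form. On the ring A oxygen pattern it is at least as good as the chosen route.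
- Against it: the key step makes two phloroglucinol rings that can be bought with the right oxygenation (1). A2 has a doubly propargylic CH2 that can isomerise to allenes and must survive heating. After A3 the hard parts remain: two hindered aroyl groups must enter at C1 in competition with C5, and ring B needs its own synthesis with differentiated oxygens.
- Comparison: the chosen route sets the ring A methyl ether by one selective etherification instead, and in return it fixes the ketone carbon on ring A before ring B exists and builds ring B in the key step.

Alternative 2: Ring A is cut at the bond between C1 and C2, C2 being a former lactone carbonyl. Forward, Mg(OMe)2 in its parent alcohol opens both 4-methoxy-2-pyranone rings of the bridged bis-pyranone A4 to methyl esters, and the CH2 between the two ketones of each arm attacks its ester (Claisen mode), giving A5.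
- For it: all methyl ethers and the O4' benzyl ether are in place before cyclisation, so A5 is one hydrogenolysis from 16. On the end game it is stronger than the chosen route (one step against three) and it needs no selective functionalisation of ring B.
- Against it: A4 needs ring B as a separately made, doubly ortho-substituted benzoate that must acylate a pyranone methyl anion twice, and the CH2 between the two pyranone rings competes for the base. The cyclisation electrophile is a β-methoxyacrylate-type ester, a poor acceptor, and the nucleophilic CH2 sits next to a hindered aroyl group. The competing aldol mode is held back only by the metal ion. A5 is formed with free O2 and O6 next to O2'–CH3 in hot alkoxide, the conditions for xanthone formation.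
- Comparison: the chosen route closes onto an unhindered methyl ketone, with the mode fixed by the substrate, and its precursor comes from two commercial compounds with no separate ring B synthesis.

Alternative 3: The C(=O)–C1' bonds are cut and ring B enters one oxidation level low. Forward, the kinetic enolate (LiN(iPr)2) of vinylogous ester A6 is C-acylated at its alpha-prime carbon by both acyl groups of 9, giving the bis(dienol ketone) A7 as a mixture of diastereomers. A quinone oxidant would then aromatise it to A8.
- For it: the nucleophile is a simple monoanion, O4' is etherified from the start so O2' and O4' need no differentiation, and it shares 9 with the chosen route. On these points it is stronger, and the step count from 9 is about the same.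
- Against it: O-acylation competes at a hindered carbonyl. The aromatisation needs an oxidant that attacks the CH–CH2 unit of ring B but spares the bridge CH2 between two very electron-rich rings. The benzyl group later needs its own hydrogenolysis.
- Comparison: the chosen route aromatises by loss of water, so no oxidant meets the diarylmethane, and the six ring B carbons come from a cheap pyranone at the correct oxidation level.

Key step: step 7

Remark: 8 and 11 are drawn as keto forms although they exist largely as enols, which changes no step. The discussion numbers ring A from the ketone-bearing carbon (C1), while the systematic names of 9 and 11 to 16 number it from the bridge carbon.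

## Route

Step 1
Reactants: 1 methyl 2,4,6-trihydroxybenzoate
Product: 2 methyl 2,6-dihydroxy-4-methoxybenzoate
Conditions: MeOH (1.1 equiv), PPh3, DIAD, THF, 0 °C to rt
Reagents that add atoms: methanol, CO
Why: Mitsunobu etherification: the two ortho hydroxyls are hydrogen-bonded to the ester and are the weaker acids, so only the para hydroxyl (O4), acidified by the para ester, is a competent pronucleophile; one equivalent of methanol keeps the reaction at mono-methylation.

Step 2
Reactants: 2 methyl 2,6-dihydroxy-4-methoxybenzoate (two molecules)
Product: 3 dimethyl 3,3'-methylenebis(2,6-dihydroxy-4-methoxybenzoate)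
Conditions: 37% aq. CH2O (0.5 equiv), 1 M aq. NaOH, 0 °C to rt; then 1 M HCl
Reagents that add atoms: formaldehyde, C=O
Why: Base-mediated hydroxymethylation of the phenoxide at C3 (Lederer–Manasse), loss of hydroxide to an ortho-quinone methide and conjugate addition of a second phenoxide give the diarylmethane. C3 and C5 of 2 are equivalent, so one constitution forms; formaldehyde is limiting so the free C5 positions of 3 are not bridged further, and the ester of a 2,6-dioxidobenzoate resists cold dilute hydroxide.

Step 3
Reactants: 3 dimethyl 3,3'-methylenebis(2,6-dihydroxy-4-methoxybenzoate)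
Product: 4 dimethyl 3,3'-methylenebis[4-methoxy-2,6-bis(methoxymethoxy)benzoate]
Conditions: NaH (6 equiv), MOMCl (6 equiv), DMF, 0 °C to rt
Reagents that add atoms: chloromethyl methyl ether, COCCl
Why: Williamson-type acetalisation: all four hydroxyls are hydrogen-bonded to the esters and flanked by substituents, so they are deprotonated irreversibly with NaH and capped with the small, reactive chloromethyl ether. The acetal ethers survive every basic step that follows and leave together in acid.

Step 4
Reactants: 4 dimethyl 3,3'-methylenebis[4-methoxy-2,6-bis(methoxymethoxy)benzoate]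
Product: 5 3,3'-methylenebis[4-methoxy-2,6-bis(methoxymethoxy)benzoic acid]
Conditions: KOH, DMSO–H2O (4:1), 80 °C, Ar; then cold 1 M HCl to pH 4
Reagents that add atoms: potassium hydroxide, [K+].[OH-]
Why: Saponification (BAc2) of a twice ortho-substituted, electron-rich ester needs the poorly solvated hydroxide of aqueous DMSO and heat; acetal and aryl methyl ethers are inert to base. Acidification is cold and only to pH 4 because the trialkoxybenzoic acid would lose acetal groups or CO2 in stronger acid.

Step 5
Reactants: 6 2,6-dimethyl-4H-pyran-4-one
Product: 8 heptane-2,4,6-trione, via barium dienolate of heptane-2,4,6-trione 7 (not isolated)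
Conditions: Ba(OH)2·8H2O, H2O, 60 °C then 0 °C; cold 2 M HCl, Et2O; used at once
Reagents that add atoms: water, O
Why: Hydrolytic ring opening of a 4-pyranone: hydroxide adds to C2 in conjugate fashion and the ring opens by retro-oxa-Michael reaction. The sparingly soluble barium salt 7 pulls the equilibrium to the open form; cold acidification releases 8, which is used at once because acid or heat closes it back to 6.

Step 6
Reactants: 5 3,3'-methylenebis[4-methoxy-2,6-bis(methoxymethoxy)benzoic acid]; 8 heptane-2,4,6-trione (two molecules)
Product: 11 bis[6-methoxy-2,4-bis(methoxymethoxy)-3-(3,5,7-trioxooctanoyl)phenyl]methane, via bis(acyl imidazolide) of the core 9 (not isolated), via trilithium trianion of heptane-2,4,6-trione 10 (not isolated)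
Conditions: 5, CDI (2.1 equiv), THF, rt to 40 °C, Ar purge; cannulated into 10 [8 (6 equiv), LiN(iPr)2 (18 equiv), THF, 0 °C] at −20 °C, then 0 °C; cold 1 M HCl to pH 4
Reagents that add atoms: none
Why: The hindered diacid is activated as its bis(acyl imidazolide) 9 under neutral conditions that spare the acetals, and each of its two acyl groups then C-acylates one molecule of trianion 10 (Claisen type) at the terminal, last-formed and most basic carbanion, so two triketone units are joined to one core. The excess of 10 absorbs the imidazole from the activation; the expelled imidazolide deprotonates the new ArCO–CH2, and that enolate protects the hindered ketone from a second addition.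

Step 7
Reactants: 11 bis[6-methoxy-2,4-bis(methoxymethoxy)-3-(3,5,7-trioxooctanoyl)phenyl]methane
Product: 13 bis[3-(2,4-dihydroxy-6-methylbenzoyl)-6-methoxy-2,4-bis(methoxymethoxy)phenyl]methane, via twofold cyclic aldol adduct 12 (not isolated)
Conditions: 1 M aq. KOH, THF, Ar, rt; then cold 1 M HCl to pH 5
Reagents that add atoms: none
Why: Aqueous hydroxide converts each arm into its polyanion; the carbanion at the CH2 between the aryl ketone and the next carbonyl (future C1') adds to the terminal methyl ketone carbon (future C6') in a 6-exo-trig aldol, allowed for either enolate orientation, forming the C1'–C6' bond and ring B; adduct 12 loses water and the two remaining ring carbonyls enolise, so aromatisation makes the sequence irreversible. The closest known reaction type is the base-induced aldol cyclisation of 1-aryl-octane-1,3,5,7-tetraones to 2,4-dihydroxy-6-methylbenzophenones, here run on two arms that are insulated by the CH2 bridge and should fold independently. The selectivity needed is between the two six-membered aldol modes: the aryl ketone carbon is flanked by two ortho acetal ethers, twisted out of conjugation and attached to an electron-rich ring, while the methyl ketone is unhindered, so only the wanted mode is open; closure from the terminal CH3 onto the third chain carbon would need a carbanion that aqueous hydroxide does not generate. No stereocentre survives: the two in each half of 12 vanish on dehydration and enolisation. Acetal and aryl methyl ethers are inert to cold aqueous base, exclusion of air protects the resorcinolate, and room temperature keeps hydroxide from cleaving the 1,3-diketone links and the 2'-phenoxide from displacing an ortho acetal ether of ring A (xanthone formation).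

Step 8
Reactants: 13 bis[3-(2,4-dihydroxy-6-methylbenzoyl)-6-methoxy-2,4-bis(methoxymethoxy)phenyl]methane
Product: 14 bis{3-[2-hydroxy-4-(methoxymethoxy)-6-methylbenzoyl]-6-methoxy-2,4-bis(methoxymethoxy)phenyl}methane
Conditions: MOMCl (2.2 equiv), iPr2NEt, CH2Cl2, 0 °C
Reagents that add atoms: chloromethyl methyl ether, COCCl
Why: Selective O-alkylation: in each ring B the 2'-OH is held in a six-membered hydrogen bond to the ketone and crowded by the twisted ring A, whereas the 4'-OH is free and the more acidic (para to the carbonyl), so a weak amine base and a slight excess of the chloromethyl ether should cap only O4'. The acetal is preferred to a silyl ether because an aryl silyl ether would be at risk under the carbonate conditions of step 9.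

Step 9
Reactants: 14 bis{3-[2-hydroxy-4-(methoxymethoxy)-6-methylbenzoyl]-6-methoxy-2,4-bis(methoxymethoxy)phenyl}methane
Product: 15 bis{6-methoxy-3-[2-methoxy-4-(methoxymethoxy)-6-methylbenzoyl]-2,4-bis(methoxymethoxy)phenyl}methane
Conditions: MeI, Cs2CO3, DMF, rt
Reagents that add atoms: iodomethane, CI
Why: Williamson methylation of the only remaining hydroxyls: the caesium phenoxide in DMF breaks the hydrogen bond to the ketone and all other oxygens are capped. Room temperature avoids attack of the 2'-phenoxide on ring A (xanthone formation).

Step 10
Reactants: 15 bis{6-methoxy-3-[2-methoxy-4-(methoxymethoxy)-6-methylbenzoyl]-2,4-bis(methoxymethoxy)phenyl}methane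
Product: 16 digriseophene A, bis[2,4-dihydroxy-3-(4-hydroxy-2-methoxy-6-methylbenzoyl)-6-methoxyphenyl]methane
Conditions: HCl (1.25 M in MeOH), rt to 40 °C
Reagents that add atoms: none
Why: Acid-catalysed acetal exchange: each ArO–CH2OCH3 is protonated and loses the phenol, and the methoxymethyl cation is trapped by the solvent as dimethoxymethane, which keeps it away from the electron-rich rings. Aryl methyl ethers, the hindered ketones and the CH2 bridge should tolerate dilute HCl near room temperature, and the product never meets base.

## Compound list

1 | methyl 2,4,6-trihydroxybenzoate | COC(=O)c1c(O)cc(O)cc1O | starting material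
2 | methyl 2,6-dihydroxy-4-methoxybenzoate | COC(=O)c1c(O)cc(OC)cc1O | intermediate
3 | dimethyl 3,3'-methylenebis(2,6-dihydroxy-4-methoxybenzoate) | COC(=O)c1c(O)cc(OC)c(Cc2c(OC)cc(O)c(C(=O)OC)c2O)c1O | intermediate
4 | dimethyl 3,3'-methylenebis[4-methoxy-2,6-bis(methoxymethoxy)benzoate] | COC(=O)c1c(OCOC)cc(OC)c(Cc2c(OC)cc(OCOC)c(C(=O)OC)c2OCOC)c1OCOC | intermediate
5 | 3,3'-methylenebis[4-methoxy-2,6-bis(methoxymethoxy)benzoic acid] | OC(=O)c1c(OCOC)cc(OC)c(Cc2c(OC)cc(OCOC)c(C(=O)O)c2OCOC)c1OCOC | intermediate
6 | 2,6-dimethyl-4H-pyran-4-one | CC1=CC(=O)C=C(C)O1 | starting material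
7 | barium dienolate of heptane-2,4,6-trione | CC(=O)C=C([O-])C=C(C)[O-].[Ba+2] | intermediate (not isolated)
8 | heptane-2,4,6-trione | CC(=O)CC(=O)CC(C)=O | intermediate
9 | bis[3-(1H-imidazol-1-ylcarbonyl)-6-methoxy-2,4-bis(methoxymethoxy)phenyl]methane | O=C(c1c(OCOC)cc(OC)c(Cc2c(OC)cc(OCOC)c(C(=O)n3ccnc3)c2OCOC)c1OCOC)n1ccnc1 | intermediate (not isolated)
10 | trilithium trianion of heptane-2,4,6-trione | [Li+].[Li+].[Li+].C=C([O-])C=C([O-])C=C(C)[O-] | intermediate (not isolated)
11 | bis[6-methoxy-2,4-bis(methoxymethoxy)-3-(3,5,7-trioxooctanoyl)phenyl]methane | COc1cc(OCOC)c(C(=O)CC(=O)CC(=O)CC(C)=O)c(OCOC)c1Cc1c(OC)cc(OCOC)c(C(=O)CC(=O)CC(=O)CC(C)=O)c1OCOC | intermediate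
12 | bis{3-[(2-hydroxy-2-methyl-4,6-dioxocyclohexyl)carbonyl]-6-methoxy-2,4-bis(methoxymethoxy)phenyl}methane (mixture of diastereomers, configuration not defined) | COc1cc(OCOC)c(C(=O)C2C(=O)CC(=O)CC2(C)O)c(OCOC)c1Cc1c(OC)cc(OCOC)c(C(=O)C2C(=O)CC(=O)CC2(C)O)c1OCOC | intermediate (not isolated)
13 | bis[3-(2,4-dihydroxy-6-methylbenzoyl)-6-methoxy-2,4-bis(methoxymethoxy)phenyl]methane | COc1cc(OCOC)c(C(=O)c2c(C)cc(O)cc2O)c(OCOC)c1Cc1c(OC)cc(OCOC)c(C(=O)c2c(C)cc(O)cc2O)c1OCOC | intermediate
14 | bis{3-[2-hydroxy-4-(methoxymethoxy)-6-methylbenzoyl]-6-methoxy-2,4-bis(methoxymethoxy)phenyl}methane | COc1cc(OCOC)c(C(=O)c2c(C)cc(OCOC)cc2O)c(OCOC)c1Cc1c(OC)cc(OCOC)c(C(=O)c2c(C)cc(OCOC)cc2O)c1OCOC | intermediate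
15 | bis{6-methoxy-3-[2-methoxy-4-(methoxymethoxy)-6-methylbenzoyl]-2,4-bis(methoxymethoxy)phenyl}methane | COc1cc(OCOC)c(C(=O)c2c(C)cc(OCOC)cc2OC)c(OCOC)c1Cc1c(OC)cc(OCOC)c(C(=O)c2c(C)cc(OCOC)cc2OC)c1OCOC | intermediate
16 | digriseophene A | COc1cc(O)c(C(=O)c2c(C)cc(O)cc2OC)c(O)c1Cc1c(OC)cc(O)c(C(=O)c2c(C)cc(O)cc2OC)c1O | target

## Step count and least certain steps

Total: 10 steps. Longest linear sequence: 9 steps from 1 (steps 1 to 4 and 6 to 10); step 5 is a one-step side branch from 6.

Step 7 (key step). The likely failures are scission of the 1,3-dicarbonyl links by hydroxide before folding, folding of only one arm, closure of an arm through oxygen to a 4-pyranone during acidification, and air oxidation of the resorcinolate. The fallback brings ring B in whole by aryllithium acylation; it sets out from 9 (made from 5 as in step 6) and returns at 13. Commercial 5-methylbenzene-1,3-diol is benzylated twice (BnBr, K2CO3, acetone) to 1,3-bis(benzyloxy)-5-methylbenzene F1. NBS in MeCN brominates one of the two equivalent positions between the methyl group and a benzyloxy group, giving 1,5-bis(benzyloxy)-2-bromo-3-methylbenzene F2. Exchange with n-BuLi in THF at −78 °C gives [2,4-bis(benzyloxy)-6-methylphenyl]lithium F3, which is acylated by 9 to bis{3-[2,4-bis(benzyloxy)-6-methylbenzoyl]-6-methoxy-2,4-bis(methoxymethoxy)phenyl}methane F4; the tetra-ortho-substituted ketone resists a second addition. Hydrogenolysis of the four benzyl ethers (H2, Pd/C, palladium metal on carbon, EtOAc) leaves the acetals and gives 13.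

Step 6. The likely failures are proton transfer instead of C–C bond formation (imidazole and the acidic product quench the trianion), reaction at only one of the two acyl groups so that only one of the two triketone units is attached, O-acylation at the internal enolates, and self-condensation of the trianion while the doubly ortho-substituted carbonyl reacts slowly. The fallback replaces the trianion by a monoanion with a single reactive carbon; it sets out from 9 and 6 and returns at 13. Pyranone 6 is deprotonated at one methyl group with LiN(SiMe3)2 in THF at −78 °C to lithium 6-methyl-2-methylidene-2H-pyran-4-olate F5 (4 equiv). Two molecules of F5 are acylated by 9 to bis{6-methoxy-2,4-bis(methoxymethoxy)-3-[(6-methyl-4-oxo-4H-pyran-2-yl)acetyl]phenyl}methane F6, a stable compound that can be purified. Aqueous KOH then opens both pyranone rings, as in step 5, to the polyanion of 11, which folds in the same pot as in step 7 to 13.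

Step 2. The likely failures are chain growth, because each ring of 3 keeps a free nucleophilic C5, and stalling at the hydroxymethyl stage on the ester-deactivated ring. The fallback separates generation of the electrophile from the coupling; it sets out from 2 and returns at 3. A Mannich reaction of 2 (aq. Me2NH, aq. CH2O, EtOH, rt) gives methyl 3-[(dimethylamino)methyl]-2,6-dihydroxy-4-methoxybenzoate F7 with exactly one carbon per ring. Heating F7 with an excess of 2 in dioxane expels dimethylamine, and the transient quinone methide is captured by 2 to give 3.

Step 4. The likely failures are no attack of hydroxide at the shielded carbonyl under conditions the rest tolerates, and loss of acetal groups or CO2 during acidification. The fallback is a redox detour in which no nucleophile has to add to the ester and stay; it sets out from 4 and returns at 5. LiAlH4 in THF at 0 °C reduces 4 to bis[3-(hydroxymethyl)-6-methoxy-2,4-bis(methoxymethoxy)phenyl]methane F8. MnO2 in CH2Cl2 oxidises F8 to bis[3-formyl-6-methoxy-2,4-bis(methoxymethoxy)phenyl]methane F9. Pinnick oxidation (NaClO2, NaH2PO4, 2-methyl-2-butene, tBuOH–H2O) at buffered pH then gives 5.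

## Further compounds

F1 | step 7 | 1,3-bis(benzyloxy)-5-methylbenzene | Cc1cc(OCc2ccccc2)cc(OCc2ccccc2)c1
F2 | step 7 | 1,5-bis(benzyloxy)-2-bromo-3-methylbenzene | Cc1cc(OCc2ccccc2)cc(OCc2ccccc2)c1Br
F3 | step 7 | [2,4-bis(benzyloxy)-6-methylphenyl]lithium | [Li]c1c(C)cc(OCc2ccccc2)cc1OCc1ccccc1
F4 | step 7 | bis{3-[2,4-bis(benzyloxy)-6-methylbenzoyl]-6-methoxy-2,4-bis(methoxymethoxy)phenyl}methane | COc1cc(OCOC)c(C(=O)c2c(C)cc(OCc3ccccc3)cc2OCc2ccccc2)c(OCOC)c1Cc1c(OC)cc(OCOC)c(C(=O)c2c(C)cc(OCc3ccccc3)cc2OCc2ccccc2)c1OCOC
F5 | step 6 | lithium 6-methyl-2-methylidene-2H-pyran-4-olate | [Li+].C=C1C=C([O-])C=C(C)O1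
F6 | step 6 | bis{6-methoxy-2,4-bis(methoxymethoxy)-3-[(6-methyl-4-oxo-4H-pyran-2-yl)acetyl]phenyl}methane | COc1cc(OCOC)c(C(=O)Cc2cc(=O)cc(C)o2)c(OCOC)c1Cc1c(OC)cc(OCOC)c(C(=O)Cc2cc(=O)cc(C)o2)c1OCOC
F7 | step 2 | methyl 3-[(dimethylamino)methyl]-2,6-dihydroxy-4-methoxybenzoate | COC(=O)c1c(O)cc(OC)c(CN(C)C)c1O
F8 | step 4 | bis[3-(hydroxymethyl)-6-methoxy-2,4-bis(methoxymethoxy)phenyl]methane | OCc1c(OCOC)cc(OC)c(Cc2c(OC)cc(OCOC)c(CO)c2OCOC)c1OCOC
F9 | step 4 | bis[3-formyl-6-methoxy-2,4-bis(methoxymethoxy)phenyl]methane | O=Cc1c(OCOC)cc(OC)c(Cc2c(OC)cc(OCOC)c(C=O)c2OCOC)c1OCOC
A1 | alternative 1 | 3-(benzyloxy)cyclobut-2-en-1-one | O=C1CC(OCc2ccccc2)=C1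
A2 | alternative 1 | 1,5-dimethoxypenta-1,4-diyne | COC#CCC#COC
A3 | alternative 1 | bis[4-(benzyloxy)-2-hydroxy-6-methoxyphenyl]methane | COc1cc(OCc2ccccc2)cc(O)c1Cc1c(OC)cc(OCc2ccccc2)cc1O
A4 | alternative 2 | 3,3'-methylenebis{6-[2-(4-(benzyloxy)-2-methoxy-6-methylphenyl)-2-oxoethyl]-4-methoxy-2H-pyran-2-one} | COc1cc(CC(=O)c2c(C)cc(OCc3ccccc3)cc2OC)oc(=O)c1Cc1c(OC)cc(CC(=O)c2c(C)cc(OCc3ccccc3)cc2OC)oc1=O
A5 | alternative 2 | 4',4'-di-O-benzyl digriseophene A | COc1cc(O)c(C(=O)c2c(C)cc(OCc3ccccc3)cc2OC)c(O)c1Cc1c(OC)cc(O)c(C(=O)c2c(C)cc(OCc3ccccc3)cc2OC)c1O
A6 | alternative 3 | 3-(benzyloxy)-5-methylcyclohex-2-en-1-one (racemic) | CC1CC(=O)C=C(OCc2ccccc2)C1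
A7 | alternative 3 | bis{3-[(4-(benzyloxy)-2-hydroxy-6-methylcyclohexa-1,3-dien-1-yl)carbonyl]-6-methoxy-2,4-bis(methoxymethoxy)phenyl}methane (enol form, one diastereomer drawn) | COc1cc(OCOC)c(C(=O)C2=C(O)C=C(OCc3ccccc3)C[C@@H]2C)c(OCOC)c1Cc1c(OC)cc(OCOC)c(C(=O)C2=C(O)C=C(OCc3ccccc3)C[C@@H]2C)c1OCOC
A8 | alternative 3 | bis{3-[4-(benzyloxy)-2-hydroxy-6-methylbenzoyl]-6-methoxy-2,4-bis(methoxymethoxy)phenyl}methane | COc1cc(OCOC)c(C(=O)c2c(C)cc(OCc3ccccc3)cc2O)c(OCOC)c1Cc1c(OC)cc(OCOC)c(C(=O)c2c(C)cc(OCc3ccccc3)cc2O)c1OCOC
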